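The readings were generated by integration for an exercise; scatter was added.

**Neighbour runs.** The north-west flask gave me the pace to start from, and the north-east flask gave the warning against trusting it.

| flask | E | X | Z | time |
|---|---|---|---|---|
| north-west | 0.400 M | 0.0120 M |  |  |
| north-east | 0.400 M | 0.0120 M | 0.120 M |  |
| west | 0.200 M | 0.0360 M |  | 170 min |

| run | time / min | [Z] / M |
|---|---|---|
| north-west run | 9.7 | 0.012 |
| north-west run | 29 | 0.036 |
| north-west run | 56 | 0.074 |
| north-west run | 89 | 0.085 |
| north-west run | 130 | 0.125 |
| north-west run | 170 | 0.159 |
| north-east run | 9.7 | 0.144 |
| north-east run | 29 | 0.181 |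
| north-east run | 56 | 0.233 |
| north-east run | 89 | 0.286 |
| north-east run | 130 | 0.331 |
| north-east run | 170 | 0.384 |

(scatter of a reading: 0.006 M)

* Z in the west run at 170 min, as a share of the E charged

- Overall: E -> Z, with X as catalyst.
- Constant volume, constant temperature.

**Fraction left.** I worked with the fraction of E left, not the fraction made, since a first-order loss is a straight line in its logarithm. By 170 min, the north-west flask's logarithm had dropped by 0.507. Dividing by cX and by the time gave 0.248 M⁻¹ min⁻¹. I call this the fade constant κ: the drop in the logarithm of the fraction of E left, per unit of cX and per minute. It is a pseudo-first-order constant divided by cX.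

**The chain.** The north-east flask, charged with Z, dropped by 1.08 in the same time, twice the north-west drop, so its E faded faster. I carried κ to the west flask all the same, on the bare assumption that the drop scales with cX, which these two runs do not test, since they had the same cX. For the west flask, κ gave a drop of 1.52, so the share made was 78.1%. I committed to that.

**Weak link.** That κ hung on one reading with a scatter of 0.006 M. The reading at 130 min gave κ = 0.240 M⁻¹ min⁻¹ and a west share of 77.0%, which was 1.1 percentage points lower than the first.

**The forecast.** The forecast differed from my reckoning and stood higher, at 86%, with this caution: “The order in X is untested”.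

**The result.** The west flask gave 80.1%, a drop of 1.61.

    X + E → Z + X (0.3114 M⁻¹ min⁻¹)
    E + Z → 2 Z (0.01674 M⁻¹ min⁻¹)
    X + E → Xa + E (0.03732 M⁻¹ min⁻¹)

**What to watch.** The quantity to follow in a repeat is κ, and the step to follow is the loss of X to Xa. The turning of X + E into Xa + E lowered the west flask's share. With the step struck out, the same west flask reached 89.3%, a drop of 2.24. Its κ then came to 0.366 M⁻¹ min⁻¹, against 0.264 M⁻¹ min⁻¹ with the step in place.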